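**Strategy.** The route rests on disconnecting the C9–C10 bond of the labdane decalin and tracing ring A back to a cyclopentanone fused to a cyclopropane whose shared bond is C4–C10. In one operation SnCl4 ionises that bond and a tethered allylsilane closes ring B. This sets the trans fusion of rings A and B (H5 anti to the C20 methyl across C5–C10), the equatorial C11 arm at C9, the 8(17)-methylene and a carboxyl-level C19 on C4. The precursor is an enantioenriched bicyclo[3.1.0]hexanone mesityl keto ester carrying a (Z)-allylsilane side chain with a silyl-protected C11 oxygen, made by copper-catalysed cyclopropanation of an E-alkene.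

Key step: step 14

**Remarks and assumptions**
- Carbon labels C1–C20 are labdane labels and are also used for the atoms of acyclic precursors that become those carbons. α means below and β above the decalin plane, with the C20 methyl β.
- Two spectator groups of the cyclopropane precursor are chosen for reasons of design. The ester is 2,4,6-trimethylphenyl (mesityl), because small alkyl esters of diazo keto esters are expected to give poor face selection with copper–bis(oxazoline) catalysts; the same hindered ester later protects C19 through the sulfone chemistry. The C11 oxygen is a TBDPS ether, because an allylic ester next to the allylsilane could ionise under SnCl4 with loss of silicon.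
- Assumption: the sense of induction of the bis(oxazoline) ligand in step 13 has to be established on the first run; the ligand antipode that gives the drawn (1R,5R,6R) cyclopropane is then used.
- The product of step 14 is a keto/enol and C4-epimer mixture. The C3 alcohol of steps 16–17 is drawn 3β (expected major); its configuration is immaterial. The product of step 24 is a mixture of C11 epimers, removed in step 25.

**Route**

Step 1
Reactants: 1 2-methyl-2-vinyloxirane (racemic)
Product: 2 (E)-4-chloro-2-methylbut-2-en-1-ol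
Conditions: TiCl4 (1.1 equiv), CH2Cl2, −85 °C; aq. HCl work-up
Reagents that add atoms: titanium tetrachloride, Cl[Ti](Cl)(Cl)Cl
Why: TiCl4 opens the vinyl epoxide at its tertiary allylic C–O bond and delivers chloride to the vinyl terminus (SN2′-type 1,4-opening), which should give mainly the E-trisubstituted allylic chlorohydrin and erases the stereocentre of the racemic epoxide.

Step 2
Reactants: 2 (E)-4-chloro-2-methylbut-2-en-1-ol
Product: 3 (E)-tert-butyl[(4-chloro-2-methylbut-2-en-1-yl)oxy]dimethylsilane
Conditions: TBSCl, imidazole, CH2Cl2, 0 °C → rt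
Reagents that add atoms: tert-butyldimethylsilyl chloride, CC(C)(C)[Si](C)(C)Cl
Why: Imidazole-promoted silylation of the primary alcohol masks the C1 oxygen for the basic and organometallic steps that follow.

Step 3
Reactants: 4 methyl acetoacetate; 3 (E)-tert-butyl[(4-chloro-2-methylbut-2-en-1-yl)oxy]dimethylsilane
Product: 6 methyl (6E)-8-[(tert-butyldimethylsilyl)oxy]-7-methyl-3-oxooct-6-enoate, via sodium lithium dianion of methyl acetoacetate 5 (not isolated)
Conditions: NaH, THF, 0 °C; n-BuLi, 0 °C; then 3, 0 °C → rt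
Reagents that add atoms: none
Why: In this acetoacetate dianion alkylation the more basic terminal carbanion displaces the primary allylic chloride by SN2 (C6–C7 bond), so the E-alkene is carried over unchanged.

Step 4
Reactants: 6 methyl (6E)-8-[(tert-butyldimethylsilyl)oxy]-7-methyl-3-oxooct-6-enoate
Product: 7 methyl (2Z,6E)-8-[(tert-butyldimethylsilyl)oxy]-7-methyl-3-{[(trifluoromethyl)sulfonyl]oxy}octa-2,6-dienoate
Conditions: Tf2O, aq. LiOH, toluene, 5 °C
Reagents that add atoms: trifluoromethanesulfonic anhydride, O=S(=O)(OS(=O)(=O)C(F)(F)F)C(F)(F)F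
Why: The lithium-chelated, U-shaped enolate is sulfonylated on oxygen to give the Z-enol triflate (ester and triflate cis), the geometry that later places the C11 arm trans to C7.

Step 5
Reactants: 7 methyl (2Z,6E)-8-[(tert-butyldimethylsilyl)oxy]-7-methyl-3-{[(trifluoromethyl)sulfonyl]oxy}octa-2,6-dienoate; 8 (trimethylsilyl)methylmagnesium chloride
Product: 9 methyl (2Z,6E)-8-[(tert-butyldimethylsilyl)oxy]-7-methyl-3-[(trimethylsilyl)methyl]octa-2,6-dienoate
Conditions: Pd(PPh3)4 (5 mol %), THF, 0 °C → rt
Reagents that add atoms: none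
Why: Kumada coupling at zerovalent palladium proceeds with retention at the vinyl triflate, and the hindered, weakly nucleophilic Grignard reagent leaves the conjugated ester untouched, giving the Z-allylsilane.

Step 6
Reactants: 9 methyl (2Z,6E)-8-[(tert-butyldimethylsilyl)oxy]-7-methyl-3-[(trimethylsilyl)methyl]octa-2,6-dienoate
Product: 10 (2Z,6E)-8-[(tert-butyldimethylsilyl)oxy]-7-methyl-3-[(trimethylsilyl)methyl]octa-2,6-dien-1-ol
Conditions: i-Bu2AlH (2.5 equiv), CH2Cl2, −78 → 0 °C; aq. potassium sodium tartrate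
Reagents that add atoms: none
Why: i-Bu2AlH reduces the conjugated ester by 1,2-addition to the allylic alcohol (C11) without touching the silicon groups or the alkene geometry.

Step 7
Reactants: 10 (2Z,6E)-8-[(tert-butyldimethylsilyl)oxy]-7-methyl-3-[(trimethylsilyl)methyl]octa-2,6-dien-1-ol
Product: 11 (2Z,6E)-1-[(tert-butyldiphenylsilyl)oxy]-8-[(tert-butyldimethylsilyl)oxy]-7-methyl-3-[(trimethylsilyl)methyl]octa-2,6-diene
Conditions: TBDPSCl, imidazole, CH2Cl2, 0 °C → rt
Reagents that add atoms: tert-butyldiphenylsilyl chloride, CC(C)(C)[Si](Cl)(c1ccccc1)c1ccccc1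
Why: Silylation with the bulkier, more acid-stable TBDPS group gives a C11 ether that is orthogonal to the TBS ether at C1 and is a poor leaving group toward SnCl4 in step 14.

Step 8
Reactants: 11 (2Z,6E)-1-[(tert-butyldiphenylsilyl)oxy]-8-[(tert-butyldimethylsilyl)oxy]-7-methyl-3-[(trimethylsilyl)methyl]octa-2,6-diene
Product: 12 (2E,6Z)-8-[(tert-butyldiphenylsilyl)oxy]-2-methyl-6-[(trimethylsilyl)methyl]octa-2,6-dien-1-ol
Conditions: pyridinium p-toluenesulfonate (0.2 equiv), MeOH, rt
Reagents that add atoms: none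
Why: Buffered acidic methanolysis cleaves a primary TBS ether far faster than a TBDPS ether and is too weak an acid to protodesilylate the allylsilane.

Step 9
Reactants: 12 (2E,6Z)-8-[(tert-butyldiphenylsilyl)oxy]-2-methyl-6-[(trimethylsilyl)methyl]octa-2,6-dien-1-ol
Product: 13 (2Z,6E)-8-bromo-1-[(tert-butyldiphenylsilyl)oxy]-7-methyl-3-[(trimethylsilyl)methyl]octa-2,6-diene
Conditions: CBr4, PPh3, 2,6-lutidine, CH2Cl2, −20 → 0 °C
Reagents that add atoms: carbon tetrabromide, BrC(Br)(Br)Br
Why: Appel bromination converts the primary allylic alcohol to the bromide by SN2 at carbon under neutral conditions, so the E-alkene stays in place and the allylsilane sees no acid.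

Step 10
Reactants: 14 2,2,6-trimethyl-4H-1,3-dioxin-4-one; 15 2,4,6-trimethylphenol
Product: 16 2,4,6-trimethylphenyl 3-oxobutanoate (mesityl acetoacetate)
Conditions: xylene, 140 °C, acetone distilled off
Reagents that add atoms: none
Why: Thermal retro-[4+2] fragmentation of the dioxinone releases acetylketene, which the hindered phenol traps as its acetoacetate.

Step 11
Reactants: 16 2,4,6-trimethylphenyl 3-oxobutanoate; 13 (2Z,6E)-8-bromo-1-[(tert-butyldiphenylsilyl)oxy]-7-methyl-3-[(trimethylsilyl)methyl]octa-2,6-diene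
Product: 18 2,4,6-trimethylphenyl (6E,10Z)-12-[(tert-butyldiphenylsilyl)oxy]-6-methyl-3-oxo-10-[(trimethylsilyl)methyl]dodeca-6,10-dienoate, via sodium lithium dianion of mesityl acetoacetate 17 (not isolated)
Conditions: NaH, THF, 0 °C; n-BuLi, 0 °C; then 13, 0 °C
Reagents that add atoms: none
Why: Acetoacetate dianion alkylation at the terminal carbanion with the reactive primary allylic bromide forms the C1–C2 bond by SN2 and completes the carbon chain with both alkene geometries in place.

Step 12
Reactants: 18 2,4,6-trimethylphenyl (6E,10Z)-12-[(tert-butyldiphenylsilyl)oxy]-6-methyl-3-oxo-10-[(trimethylsilyl)methyl]dodeca-6,10-dienoate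
Product: 19 2,4,6-trimethylphenyl (6E,10Z)-12-[(tert-butyldiphenylsilyl)oxy]-2-diazo-6-methyl-3-oxo-10-[(trimethylsilyl)methyl]dodeca-6,10-dienoate
Conditions: 4-acetamidobenzenesulfonyl azide, Et3N, MeCN, 0 °C → rt
Reagents that add atoms: 4-acetamidobenzenesulfonyl azide, CC(=O)Nc1ccc(cc1)S(=O)(=O)N=[N+]=[N-]
Why: Regitz diazo transfer from the sulfonyl azide to the amine-generated enolate of the 1,3-dicarbonyl unit installs the diazo group at C4.

Step 13
Reactants: 19 2,4,6-trimethylphenyl (6E,10Z)-12-[(tert-butyldiphenylsilyl)oxy]-2-diazo-6-methyl-3-oxo-10-[(trimethylsilyl)methyl]dodeca-6,10-dienoate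
Product: 20 2,4,6-trimethylphenyl (1R,5R,6R)-6-{(3Z)-5-[(tert-butyldiphenylsilyl)oxy]-3-[(trimethylsilyl)methyl]pent-3-en-1-yl}-5-methyl-2-oxobicyclo[3.1.0]hexane-1-carboxylate
Conditions: (CuOTf)2·C6H6 (5 mol %), 2,2′-(propane-2,2-diyl)bis[(4S)-4-isopropyl-4,5-dihydrooxazole] or its enantiomer (12 mol %), toluene, 50 °C, slow addition of 19
Reagents that add atoms: none
Why: The copper carbene adds to the nearby electron-rich C5=C10 alkene in a concerted intramolecular cyclopropanation that is necessarily cis-fused and stereospecific, so the E geometry puts the C6 arm cis to the C20 methyl, while the C2-symmetric bis(oxazoline) ligand together with the bulky mesityl ester differentiates the alkene faces and sets C4, C5 and C10 in absolute terms.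

Step 14
Reactants: 20 2,4,6-trimethylphenyl (1R,5R,6R)-6-{(3Z)-5-[(tert-butyldiphenylsilyl)oxy]-3-[(trimethylsilyl)methyl]pent-3-en-1-yl}-5-methyl-2-oxobicyclo[3.1.0]hexane-1-carboxylate
Product: 22 2,4,6-trimethylphenyl 5-{[(tert-butyldiphenylsilyl)oxy]methyl}-4a-methyl-6-methylidene-2-oxodecahydronaphthalene-1-carboxylate (trans-decalin; 5α-H; 9α-H with the C11 arm β; 10β-CH3; C4 epimers plus enol), via trichlorotin enolate 21 (not isolated)
Conditions: SnCl4 (1.3 equiv), 2,6-di-tert-butyl-4-methylpyridine (0.3 equiv), CH2Cl2, −78 → −20 °C; aq. NaHCO3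
Reagents that add atoms: none
Why: SnCl4 chelates the keto ester and the cyclopropane ionises at C4–C10 toward the tertiary carbon, the allylsilane attacking C10 through C9 from the side opposite the departing C4 while the β-silyl cation left at C8 loses silicon to give the 8(17)-methylene and a tin enolate that water protonates. The closest known reaction type is the Lewis-acid opening of acylcyclopropanes with participation of a tethered alkene, here terminated as an intramolecular Hosomi–Sakurai allylation. Ring B closes in a 6-endo-trig sense with respect to the allylsilane alkene (exo-tet at C10, the leaving C4 lying outside the new ring) through a chair, and ring A is not closed by a new bond but arises by expansion of the five-membered ring when the shared bond breaks. C10 is set by the invertive anti displacement and, because C5 keeps its configuration from step 13, H5 ends anti to the C20 methyl (trans fusion); C9 is set by the chair together with the Z geometry of the allylsilane, which puts the C11 arm (trans to C7) equatorial. The step needs cleavage of C4–C10 over C4–C5 and ring closure over chloride capture, proton loss or loss of the C11 oxygen: the first is secured by tertiary versus secondary cation stability, the others by the unconjugated, nucleophilic allylsilane held close to C10, the poorly ionising silyl ether at C11 and a hindered pyridine that removes adventitious acid.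

Step 15
Reactants: 22 2,4,6-trimethylphenyl 5-{[(tert-butyldiphenylsilyl)oxy]methyl}-4a-methyl-6-methylidene-2-oxodecahydronaphthalene-1-carboxylate
Product: 23 2,4,6-trimethylphenyl 5-{[(tert-butyldiphenylsilyl)oxy]methyl}-1,4a-dimethyl-6-methylidene-2-oxodecahydronaphthalene-1-carboxylate (4α-CH3, 4β-CO2Ar, 5α-H, 9α-H, 10β-CH3)
Conditions: MeI (excess), K2CO3, acetone, rt
Reagents that add atoms: iodomethane, CI
Why: C-Alkylation of the β-keto ester enolate with MeI should occur on the α face, away from the axial C20 methyl, so the new methyl (C18) is equatorial and the ester carbon (C19) axial and β.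

Step 16
Reactants: 23 (3-oxo ester)
Product: 24 2,4,6-trimethylphenyl 5-{[(tert-butyldiphenylsilyl)oxy]methyl}-2-hydroxy-1,4a-dimethyl-6-methylidenedecahydronaphthalene-1-carboxylate (3β-OH expected; otherwise as 23)
Conditions: NaBH4, THF/i-PrOH, 0 °C
Reagents that add atoms: none
Why: NaBH4 reduces the hindered C3 ketone (hydride from the α face, giving mainly the equatorial 3β-alcohol) and leaves the neopentyl aryl ester alone; the configuration at C3 is immaterial because the oxygen is removed.

Step 17
Reactants: 24 (3-hydroxy ester)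
Product: 25 2,4,6-trimethylphenyl 5-{[(tert-butyldiphenylsilyl)oxy]methyl}-2-[(1H-imidazole-1-carbothioyl)oxy]-1,4a-dimethyl-6-methylidenedecahydronaphthalene-1-carboxylate
Conditions: 1,1′-thiocarbonyldiimidazole, DMAP (cat.), toluene, 90 °C
Reagents that add atoms: 1,1′-thiocarbonyldiimidazole, S=C(n1ccnc1)n1ccnc1
Why: Acylation of the secondary alcohol with thiocarbonyldiimidazole gives the thiocarbonyl derivative needed for radical deoxygenation (first half of the Barton–McCombie sequence).

Step 18
Reactants: 25 (imidazole thiocarbamate)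
Product: 26 2,4,6-trimethylphenyl 5-{[(tert-butyldiphenylsilyl)oxy]methyl}-1,4a-dimethyl-6-methylidenedecahydronaphthalene-1-carboxylate (4α-CH3, 4β-CO2Ar, 5α-H, 9α-H, 10β-CH3)
Conditions: Bu3SnH, AIBN (cat.), toluene, 100 °C
Reagents that add atoms: none
Why: In this Barton–McCombie deoxygenation the stannyl radical adds to sulfur and the C3–O bond fragments to a secondary radical that has no alkene within reach and is reduced by Bu3SnH, leaving the ester, the silyl ether and the exocyclic alkene untouched.

Step 19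
Reactants: 26 (C11 silyl ether)
Product: 27 2,4,6-trimethylphenyl 5-(hydroxymethyl)-1,4a-dimethyl-6-methylidenedecahydronaphthalene-1-carboxylate
Conditions: Bu4NF, AcOH, THF, rt
Reagents that add atoms: none
Why: Fluoride cleaves the Si–O bond of the primary silyl ether, and the acetic acid buffer keeps the medium non-basic for the aryl ester.

Step 20
Reactants: 27 (C11 alcohol)
Product: 28 2,4,6-trimethylphenyl 1,4a-dimethyl-6-methylidene-5-[(phenylsulfanyl)methyl]decahydronaphthalene-1-carboxylate
Conditions: PhSSPh, n-Bu3P, pyridine, rt → 60 °C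
Reagents that add atoms: diphenyl disulfide, c1ccc(SSc2ccccc2)cc1
Why: Phosphine-mediated thioetherification with a disulfide (Mitsunobu-type SN2 of an alkoxyphosphonium ion by thiolate) works on β-branched primary alcohols and places sulfur on C11 without affecting C9.

Step 21
Reactants: 28 (C11 sulfide)
Product: 29 2,4,6-trimethylphenyl 1,4a-dimethyl-6-methylidene-5-[(phenylsulfonyl)methyl]decahydronaphthalene-1-carboxylate
Conditions: (NH4)6Mo7O24·4H2O (10 mol %), 30% H2O2, EtOH, 0 °C → rt
Reagents that add atoms: hydrogen peroxide, OO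
Why: Molybdate-catalysed oxidation with H2O2 takes the sulfide to the sulfone and is slow toward unactivated alkenes, so the exocyclic alkene should survive.

Step 22
Reactants: 30 (S)-2-methylglycidol
Product: 31 (R)-2-methyloxirane-2-carbaldehyde
Conditions: (COCl)2, DMSO, CH2Cl2, −78 °C; Et3N, −78 → 0 °C; distillation
Reagents that add atoms: none
Why: Swern oxidation of the primary alcohol stops at the aldehyde and leaves the epoxide and the quaternary stereocentre, which has no α hydrogen, untouched (the descriptor changes only through priorities).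

Step 23
Reactants: 31 (R)-2-methyloxirane-2-carbaldehyde
Product: 32 (S)-2-methyl-2-vinyloxirane
Conditions: Ph3PCH3Br, NaH, DMSO, rt; then 31, rt; product distilled from the flask into a cold trap
Reagents that add atoms: methyltriphenylphosphonium bromide, [Br-].C[P+](c1ccccc1)(c1ccccc1)c1ccccc1
Why: Wittig methylenation of the non-enolisable epoxy aldehyde gives the vinyl epoxide with the stereocentre untouched, and the volatile product is separated from DMSO by distillation.

Step 24
Reactants: 29 (C11 sulfone); 32 (S)-2-methyl-2-vinyloxirane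
Product: 34 2,4,6-trimethylphenyl 5-[(3R)-3-hydroxy-3-methyl-1-(phenylsulfonyl)pent-4-en-1-yl]-1,4a-dimethyl-6-methylidenedecahydronaphthalene-1-carboxylate (13R; C11 epimers), via lithiated sulfone 33 (not isolated)
Conditions: LiN(i-Pr)2, THF, −78 °C; then 32 (3 equiv), DMPU, −78 °C → rt
Reagents that add atoms: none
Why: The lithiated sulfone, a stabilised carbanion, should open the epoxide by SN2 at its unhindered CH2 carbon (the quaternary allylic carbon is blocked), forming the C11–C12 bond and carrying the untouched stereocentre of 32 into C13 as 13R, while the hindered aryl ester resists the amide base.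

Step 25
Reactants: 34 (γ-hydroxy sulfone)
Product: 35 2,4,6-trimethylphenyl (13R)-13-hydroxylabda-8(17),14-dien-19-oate
Conditions: Na/Hg (6% Na), Na2HPO4, MeOH/THF, −20 → 0 °C
Reagents that add atoms: none
Why: Julia-type reductive desulfonylation by electron transfer from sodium amalgam cleaves the C11–S bond and methanol protonates the carbanion, while the γ-hydroxyl, the alkenes and the ester are not reduced.

Step 26
Reactants: 35 (hydroxy ester)
Product: 36 (13R)-labda-8(17),14-diene-13,19-diol
Conditions: LiAlH4, THF, 0 °C → reflux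
Reagents that add atoms: none
Why: LiAlH4 reduces the hindered axial aryl ester to the primary C19 alcohol and releases the phenol, while the tertiary alcohol is only deprotonated and the isolated alkenes are inert.

Step 27
Reactants: 36 (13R)-labda-8(17),14-diene-13,19-diol; 37 (E)-2-methylbut-2-enoyl chloride (tigloyl chloride)
Product: 38 (13R)-13-hydroxylabda-8(17),14-dien-19-yl (2E)-2-methylbut-2-enoate (CNP0313179.1)
Conditions: pyridine, DMAP (cat.), CH2Cl2, 0 °C → rt
Reagents that add atoms: none
Why: DMAP-catalysed acylation should take place only at the primary C19 hydroxyl because the tertiary allylic C13 hydroxyl is far less reactive, and the E-configured tigloyl group is the stable isomer and is transferred unchanged.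

**Compound list**

1 | 2-methyl-2-vinyloxirane (racemic) | C=CC1(C)CO1 | starting material
2 | (E)-4-chloro-2-methylbut-2-en-1-ol | OC/C(C)=C/CCl | intermediate
3 | (E)-tert-butyl[(4-chloro-2-methylbut-2-en-1-yl)oxy]dimethylsilane | CC(C)(C)[Si](C)(C)OC/C(C)=C/CCl | intermediate
4 | methyl acetoacetate | COC(=O)CC(C)=O | starting material
5 | sodium lithium dianion of methyl acetoacetate | [Na+].[Li+].[CH2-]C(=O)[CH-]C(=O)OC | intermediate
6 | methyl (6E)-8-[(tert-butyldimethylsilyl)oxy]-7-methyl-3-oxooct-6-enoate | COC(=O)CC(=O)CC/C=C(\C)CO[Si](C)(C)C(C)(C)C | intermediate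
7 | methyl (2Z,6E)-8-[(tert-butyldimethylsilyl)oxy]-7-methyl-3-{[(trifluoromethyl)sulfonyl]oxy}octa-2,6-dienoate | COC(=O)/C=C(\OS(=O)(=O)C(F)(F)F)CC/C=C(\C)CO[Si](C)(C)C(C)(C)C | intermediate
8 | (trimethylsilyl)methylmagnesium chloride | C[Si](C)(C)C[Mg]Cl | starting material
9 | methyl (2Z,6E)-8-[(tert-butyldimethylsilyl)oxy]-7-methyl-3-[(trimethylsilyl)methyl]octa-2,6-dienoate | COC(=O)/C=C(\C[Si](C)(C)C)CC/C=C(\C)CO[Si](C)(C)C(C)(C)C | intermediate
10 | (2Z,6E)-8-[(tert-butyldimethylsilyl)oxy]-7-methyl-3-[(trimethylsilyl)methyl]octa-2,6-dien-1-ol | OC/C=C(\C[Si](C)(C)C)CC/C=C(\C)CO[Si](C)(C)C(C)(C)C | intermediate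
11 | (2Z,6E)-1-[(tert-butyldiphenylsilyl)oxy]-8-[(tert-butyldimethylsilyl)oxy]-7-methyl-3-[(trimethylsilyl)methyl]octa-2,6-diene | CC(C)(C)[Si](c1ccccc1)(c1ccccc1)OC/C=C(\C[Si](C)(C)C)CC/C=C(\C)CO[Si](C)(C)C(C)(C)C | intermediate
12 | (2E,6Z)-8-[(tert-butyldiphenylsilyl)oxy]-2-methyl-6-[(trimethylsilyl)methyl]octa-2,6-dien-1-ol | CC(C)(C)[Si](c1ccccc1)(c1ccccc1)OC/C=C(\C[Si](C)(C)C)CC/C=C(\C)CO | intermediate
13 | (2Z,6E)-8-bromo-1-[(tert-butyldiphenylsilyl)oxy]-7-methyl-3-[(trimethylsilyl)methyl]octa-2,6-diene | CC(C)(C)[Si](c1ccccc1)(c1ccccc1)OC/C=C(\C[Si](C)(C)C)CC/C=C(\C)CBr | intermediate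
14 | 2,2,6-trimethyl-4H-1,3-dioxin-4-one | CC1=CC(=O)OC(C)(C)O1 | starting material
15 | 2,4,6-trimethylphenol | Cc1cc(C)c(O)c(C)c1 | starting material
16 | 2,4,6-trimethylphenyl 3-oxobutanoate | CC(=O)CC(=O)Oc1c(C)cc(C)cc1C | intermediate
17 | sodium lithium dianion of mesityl acetoacetate | [Na+].[Li+].[CH2-]C(=O)[CH-]C(=O)Oc1c(C)cc(C)cc1C | intermediate
18 | 2,4,6-trimethylphenyl (6E,10Z)-12-[(tert-butyldiphenylsilyl)oxy]-6-methyl-3-oxo-10-[(trimethylsilyl)methyl]dodeca-6,10-dienoate | CC(C)(C)[Si](c1ccccc1)(c1ccccc1)OC/C=C(\C[Si](C)(C)C)CC/C=C(\C)CCC(=O)CC(=O)Oc1c(C)cc(C)cc1C | intermediate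
19 | 2,4,6-trimethylphenyl (6E,10Z)-12-[(tert-butyldiphenylsilyl)oxy]-2-diazo-6-methyl-3-oxo-10-[(trimethylsilyl)methyl]dodeca-6,10-dienoate | CC(C)(C)[Si](c1ccccc1)(c1ccccc1)OC/C=C(\C[Si](C)(C)C)CC/C=C(\C)CCC(=O)C(=[N+]=[N-])C(=O)Oc1c(C)cc(C)cc1C | intermediate
20 | 2,4,6-trimethylphenyl (1R,5R,6R)-6-{(3Z)-5-[(tert-butyldiphenylsilyl)oxy]-3-[(trimethylsilyl)methyl]pent-3-en-1-yl}-5-methyl-2-oxobicyclo[3.1.0]hexane-1-carboxylate | CC(C)(C)[Si](c1ccccc1)(c1ccccc1)OC/C=C(\C[Si](C)(C)C)CC[C@@H]1[C@@]2(C)CCC(=O)[C@@]12C(=O)Oc1c(C)cc(C)cc1C | intermediate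
21 | trichlorotin enolate of 22 (C3–O–SnCl3, C3=C4) | CC(C)(C)[Si](c1ccccc1)(c1ccccc1)OC[C@H]1C(=C)CC[C@H]2C(C(=O)Oc3c(C)cc(C)cc3C)=C(O[Sn](Cl)(Cl)Cl)CC[C@]12C | intermediate
22 | 2,4,6-trimethylphenyl 5-{[(tert-butyldiphenylsilyl)oxy]methyl}-4a-methyl-6-methylidene-2-oxodecahydronaphthalene-1-carboxylate (5α-H, 9α-H, 10β-CH3; C4 epimers and enol) | CC(C)(C)[Si](c1ccccc1)(c1ccccc1)OC[C@H]1C(=C)CC[C@H]2C(C(=O)Oc3c(C)cc(C)cc3C)C(=O)CC[C@]12C | intermediate
23 | 2,4,6-trimethylphenyl 5-{[(tert-butyldiphenylsilyl)oxy]methyl}-1,4a-dimethyl-6-methylidene-2-oxodecahydronaphthalene-1-carboxylate (4α-CH3, 4β-CO2Ar, 5α-H, 9α-H, 10β-CH3) | CC(C)(C)[Si](c1ccccc1)(c1ccccc1)OC[C@H]1C(=C)CC[C@H]2[C@@](C)(C(=O)Oc3c(C)cc(C)cc3C)C(=O)CC[C@]12C | intermediate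
24 | 3β-hydroxy analogue of 23 (2-hydroxy in naphthalene numbering) | CC(C)(C)[Si](c1ccccc1)(c1ccccc1)OC[C@H]1C(=C)CC[C@H]2[C@@](C)(C(=O)Oc3c(C)cc(C)cc3C)[C@@H](O)CC[C@]12C | intermediate
25 | 3β-O-(imidazole-1-carbothioyl) derivative of 24 | CC(C)(C)[Si](c1ccccc1)(c1ccccc1)OC[C@H]1C(=C)CC[C@H]2[C@@](C)(C(=O)Oc3c(C)cc(C)cc3C)[C@@H](OC(=S)n3ccnc3)CC[C@]12C | intermediate
26 | 2,4,6-trimethylphenyl 5-{[(tert-butyldiphenylsilyl)oxy]methyl}-1,4a-dimethyl-6-methylidenedecahydronaphthalene-1-carboxylate (4α-CH3, 4β-CO2Ar, 5α-H, 9α-H, 10β-CH3) | CC(C)(C)[Si](c1ccccc1)(c1ccccc1)OC[C@H]1C(=C)CC[C@H]2[C@@](C)(C(=O)Oc3c(C)cc(C)cc3C)CCC[C@]12C | intermediate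
27 | 2,4,6-trimethylphenyl 5-(hydroxymethyl)-1,4a-dimethyl-6-methylidenedecahydronaphthalene-1-carboxylate (same configuration) | OC[C@H]1C(=C)CC[C@H]2[C@@](C)(C(=O)Oc3c(C)cc(C)cc3C)CCC[C@]12C | intermediate
28 | 2,4,6-trimethylphenyl 1,4a-dimethyl-6-methylidene-5-[(phenylsulfanyl)methyl]decahydronaphthalene-1-carboxylate (same configuration) | c1ccc(cc1)SC[C@H]1C(=C)CC[C@H]2[C@@](C)(C(=O)Oc3c(C)cc(C)cc3C)CCC[C@]12C | intermediate
29 | 2,4,6-trimethylphenyl 1,4a-dimethyl-6-methylidene-5-[(phenylsulfonyl)methyl]decahydronaphthalene-1-carboxylate (same configuration) | O=S(=O)(c1ccccc1)C[C@H]1C(=C)CC[C@H]2[C@@](C)(C(=O)Oc3c(C)cc(C)cc3C)CCC[C@]12C | intermediate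
30 | (S)-2-methylglycidol | OC[C@@]1(C)CO1 | starting material
31 | (R)-2-methyloxirane-2-carbaldehyde | O=C[C@@]1(C)CO1 | intermediate
32 | (S)-2-methyl-2-vinyloxirane | C=C[C@@]1(C)CO1 | intermediate
33 | C11-lithiated sulfone from 29 | [Li+].O=S(=O)(c1ccccc1)[CH-][C@H]1C(=C)CC[C@H]2[C@@](C)(C(=O)Oc3c(C)cc(C)cc3C)CCC[C@]12C | intermediate
34 | 2,4,6-trimethylphenyl 5-[(3R)-3-hydroxy-3-methyl-1-(phenylsulfonyl)pent-4-en-1-yl]-1,4a-dimethyl-6-methylidenedecahydronaphthalene-1-carboxylate (13R; C11 epimers) | C=C[C@](C)(O)CC(S(=O)(=O)c1ccccc1)[C@H]1C(=C)CC[C@H]2[C@@](C)(C(=O)Oc3c(C)cc(C)cc3C)CCC[C@]12C | intermediate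
35 | 2,4,6-trimethylphenyl (13R)-13-hydroxylabda-8(17),14-dien-19-oate | C=C[C@](C)(O)CC[C@H]1C(=C)CC[C@H]2[C@@](C)(C(=O)Oc3c(C)cc(C)cc3C)CCC[C@]12C | intermediate
36 | (13R)-labda-8(17),14-diene-13,19-diol | C=C[C@](C)(O)CC[C@H]1C(=C)CC[C@H]2[C@@](C)(CO)CCC[C@]12C | intermediate
37 | (E)-2-methylbut-2-enoyl chloride | C/C=C(\C)C(Cl)=O | starting material
38 | (13R)-13-hydroxylabda-8(17),14-dien-19-yl (2E)-2-methylbut-2-enoate | C=C[C@](C)(O)CC[C@H]1C(=C)CC[C@H]2[C@@](C)(COC(=O)/C(C)=C/C)CCC[C@]12C | target

**Step count.** 27 steps in total. The longest linear sequence is 24 steps (steps 1–9, 11–21 and 24–27); steps 10, 22 and 23 make the two side fragments.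

**Steps most likely to fail**

1. Step 14. The C10 cation may be intercepted by chloride or lose a proton before ring B closes, or the allylsilane may be lost by protodesilylation. The fallback leaves the cationic manifold: it sets out from 18 and comes back at 23. Compound 18 is C-methylated (MeI, K2CO3, acetone) to the racemic 2,6-dimethyl keto ester F1, which is cyclised with Mn(OAc)3·2H2O and Cu(OAc)2·H2O in AcOH at room temperature. In this oxidative radical bicyclisation the trivalent-manganese enolate gives the C4 radical, two 6-endo closures form C4–C5 and C9–C10, divalent copper oxidises the C8 radical and silicon leaves to give the 8(17)-alkene. The product is racemic 23, that is 23 together with its enantiomer F2, and the two are separated by preparative chromatography on a chiral stationary phase before step 16.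

2. Step 13. Face discrimination by the copper carbene may be insufficient, or the carbene may be diverted into dimerisation or attack on the distal allylsilane alkene. The fallback replaces asymmetric catalysis by resolution: it sets out from 19 and comes back at 20. Compound 19 is cyclopropanated with the achiral catalyst Rh2(OAc)4 (1 mol %, CH2Cl2, rt) to racemic 20, that is 20 together with its (1S,5S,6S) enantiomer F3, and the enantiomers are separated by preparative supercritical-fluid chromatography on a chiral stationary phase.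

3. Step 24. The carbanion may attack the vinyl terminus (SN2′) instead of the epoxide CH2, or the opening by the hindered carbanion may be so slow that the epoxide is consumed otherwise. The fallback installs the vinyl group after the C11–C12 bond is made: it sets out from 29 and comes back at 35. (S)-2-Methylglycidol 30 is silylated (TBSCl, imidazole) to the (R)-configured silyl ether F4, a non-allylic epoxide that can be activated safely. Sulfone 29 is lithiated (n-BuLi, THF, −78 °C) and opens F4 at its CH2 carbon in the presence of BF3·OEt2 to give the hydroxy sulfone F5. Desulfonylation (Na/Hg, Na2HPO4, MeOH) gives the silyl ether F6, and Bu4NF gives the 13,14-diol F7. Oxidation of the primary hydroxyl (SO3·pyridine, DMSO, i-Pr2NEt) gives the α-hydroxy aldehyde F8, and Wittig methylenation (Ph3PCH3Br, KN(SiMe3)2, THF, excess ylide) gives 35.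

**Further compounds**

F1 | step 14 | 2,4,6-trimethylphenyl (6E,10Z)-12-[(tert-butyldiphenylsilyl)oxy]-2,6-dimethyl-3-oxo-10-[(trimethylsilyl)methyl]dodeca-6,10-dienoate (racemic at C2) | CC(C)(C)[Si](c1ccccc1)(c1ccccc1)OC/C=C(\C[Si](C)(C)C)CC/C=C(\C)CCC(=O)C(C)C(=O)Oc1c(C)cc(C)cc1C
F2 | step 14 | enantiomer of 23 | CC(C)(C)[Si](c1ccccc1)(c1ccccc1)OC[C@@H]1C(=C)CC[C@@H]2[C@](C)(C(=O)Oc3c(C)cc(C)cc3C)C(=O)CC[C@@]12C
F3 | step 13 | enantiomer of 20, (1S,5S,6S) | CC(C)(C)[Si](c1ccccc1)(c1ccccc1)OC/C=C(\C[Si](C)(C)C)CC[C@H]1[C@]2(C)CCC(=O)[C@]12C(=O)Oc1c(C)cc(C)cc1C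
F4 | step 24 | (R)-tert-butyldimethyl[(2-methyloxiran-2-yl)methoxy]silane | CC(C)(C)[Si](C)(C)OC[C@@]1(C)CO1
F5 | step 24 | 2,4,6-trimethylphenyl 5-[(3R)-4-[(tert-butyldimethylsilyl)oxy]-3-hydroxy-3-methyl-1-(phenylsulfonyl)butyl]-1,4a-dimethyl-6-methylidenedecahydronaphthalene-1-carboxylate (C11 epimers) | CC(C)(C)[Si](C)(C)OC[C@](C)(O)CC(S(=O)(=O)c1ccccc1)[C@H]1C(=C)CC[C@H]2[C@@](C)(C(=O)Oc3c(C)cc(C)cc3C)CCC[C@]12C
F6 | step 24 | 2,4,6-trimethylphenyl 5-[(3R)-4-[(tert-butyldimethylsilyl)oxy]-3-hydroxy-3-methylbutyl]-1,4a-dimethyl-6-methylidenedecahydronaphthalene-1-carboxylate | CC(C)(C)[Si](C)(C)OC[C@](C)(O)CC[C@H]1C(=C)CC[C@H]2[C@@](C)(C(=O)Oc3c(C)cc(C)cc3C)CCC[C@]12C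
F7 | step 24 | 2,4,6-trimethylphenyl 5-[(3R)-3,4-dihydroxy-3-methylbutyl]-1,4a-dimethyl-6-methylidenedecahydronaphthalene-1-carboxylate | OC[C@](C)(O)CC[C@H]1C(=C)CC[C@H]2[C@@](C)(C(=O)Oc3c(C)cc(C)cc3C)CCC[C@]12C
F8 | step 24 | 2,4,6-trimethylphenyl 5-[(3R)-3-hydroxy-3-methyl-4-oxobutyl]-1,4a-dimethyl-6-methylidenedecahydronaphthalene-1-carboxylate | O=C[C@](C)(O)CC[C@H]1C(=C)CC[C@H]2[C@@](C)(C(=O)Oc3c(C)cc(C)cc3C)CCC[C@]12C
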